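## Structural features

The target is a flavanonol: a chroman-4-one in which benzo ring A is fused to the dihydropyranone ring C, and C2 carries aryl ring B through a single C–C bond. Its only stereocentres are neighbours and trans to each other, both R: C2 is a benzylic ether carbon bound to O1, and C3 lies α to the C4 ketone and bears a methyl ether in place of the usual hydroxyl. Ring A holds 5-OH (hydrogen-bonded to the C4 carbonyl), 6-OH and 7-OMe, and ring B holds 2'-OH, 3'-OH and 4'-OMe, so each aryl ring is a 1,2,3-trioxygenated array containing an air-sensitive catechol. Base opens ring C by β-elimination of the ring A phenoxide after deprotonation at C3, which would scramble both stereocentres. Acid or strong Lewis acids can ionise the C2–O1 bond, whose cation is stabilised by the ortho and para oxygens of ring B, or cleave the C3 methyl ether. The difficulty therefore lies less in the skeleton than in placing three methyl ethers and four free hydroxyls correctly around a single-enantiomer trans pair that tolerates neither strong base nor strong acid. The key step exploits the fact that the C5 hydroxyl has C6 as its only unsubstituted ortho carbon and the C2' hydroxyl has C3' as its only unsubstituted ortho carbon, so both catechol oxygens can be added last by phenol-directed oxygenation of a 6,3'-dideoxy compound built from phloroglucinol- and resorcinol-type rings. In intermediates that lack oxygen on C3 the same spatial arrangement at C2 is named S, because the CIP ranking of C3 and the aryl carbon is reversed.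

## Logic of the disconnections

**18 to 16 (through 17).** The C6–O and C3'–O bonds are cut. Each is the second oxygen of a catechol and sits on the single free carbon ortho to an existing hydroxyl. Removing them turns two 1,2,3-trioxygenated rings into rings that derive from symmetric commercial phenols, and keeps the most oxidation-sensitive groups out of every earlier step. The forward step must oxygenate two different phenols, one of them chelated, only at the ortho carbon. It must leave the C4 ketone, the C2–H bond and both stereocentres alone, and end in a reduction so that 18 is released directly.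

**16 to 15.** The two phenolic O–H bonds are traced back to O–benzyl bonds. Both phenols carry the same group so that one neutral hydrogenolysis frees them. A methyl ether on O5 is deliberately avoided, because its removal would need a boron or aluminium halide that could also attack the C3 methyl ether or ionise C2–O1. The gain is that no earlier step sees a free phenol. The forward step must cleave two aryl benzyl ethers without hydrogenolysing the cyclic benzylic C2–O1 bond.

**15 to 14.** The O–CH3 bond at C3 is cut. This leads to a 3-hydroxy compound that α-oxidation can supply. The forward step must methylate an α-hydroxy ketone whose enolate would expel the ring A phenoxide, so it has to run without a strong base.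

**14 to 11 (through 12 and 13).** The C3–O bond is cut. This leaves one stereocentre, C2, which is then used to control C3. The forward oxidation must go through a neutral enol derivative and not an enolate, and the oxidant must approach anti to the aryl group.

**11 to 5 and 10.** The C2–C1' bond is cut. This is the convergent disconnection: it divides the molecule into a ring A/C half and a ring B half of similar size. It is also the bond whose formation can set C2 by catalyst control on a flat acceptor. The forward step must transfer an ortho-alkoxy aryl group enantioface-selectively to a vinylogous ester, under conditions mild enough not to open the product.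

**5 to 3 (through 4).** The pyranone is opened at O1–C2 and C2–C3, so that C2 becomes a one-carbon unit delivered by a formamide acetal. The gain is a simple ortho-hydroxy aryl methyl ketone. The forward step must condense at the methyl group and close the ring under acid without cleaving the peri benzyl ether.

**3 to 1 and 2.** One O–benzyl bond is cut. Compound 1 is symmetric, so protecting one hydroxyl raises no regiochemical question and leaves the other to become O1. The forward step must stop at monoalkylation of a diol.

**10 to 7 (through 8 and 9).** The C–B bond is cut back to a C–Br bond. The bromine already marks the carbon that becomes C1', ortho to the future 2'-oxygen and para to the methoxyl. The forward step must achieve halogen–metal exchange at low temperature beside a benzyl ether.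

**7 to 6 and 2.** The O–benzyl bond is cut, which leads to a commercial bromophenol. The forward step is a plain phenol alkylation that must leave the aryl bromide untouched.

## Other disconnections considered

Alternative 1: The cut is C3–C4. The racemic dialdehyde 2-[4-(benzyloxy)-2-formyl-3,5-dimethoxyphenoxy]-2-[2,3-bis(benzyloxy)-4-methoxyphenyl]acetaldehyde A1 would be treated with a chiral triazolium-derived carbene. The ring A aldehyde of A1 would become the acyl anion equivalent and add to the aliphatic aldehyde, closing ring C. Because the α-aryl-α-aryloxy aldehyde centre of A1 is labile, one C2 epimer could be funnelled into (2R,3R)-6-(benzyloxy)-2-[2,3-bis(benzyloxy)-4-methoxyphenyl]-3-hydroxy-5,7-dimethoxychroman-4-one A2. In its favour, ring C and both stereocentres would arise in one organocatalytic step from a racemate, and all ring oxygens are present from the start, so the oxygenation pattern is never in doubt; on that point this plan is better than the chosen one. Against it, the ring A aldehyde of A1 is electron-rich and flanked by two ortho oxygens, so carbene addition should be slow, the more electrophilic aliphatic aldehyde could take the donor role instead, and the ketol A2 can epimerise or tautomerise under the basic conditions. After the key step, A2 still needs O-methylation at C3 (equal to the chosen plan, which has the same liability), then a chelation-controlled 5-O-demethylation by a boron halide next to the C3 methyl ether, then hydrogenolysis. In comparison, it is structurally safer on oxygen placement. Mechanistically its stereocontrol rests on a less secure dynamic resolution, against ligand control followed by substrate control in the chosen plan. In step economy it is longer, because both hexa-oxygenated halves of A1 need several steps each and three steps follow the key step.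

Alternative 2: The cuts are C2–C3 and C3–O. Rh2(OAc)4 would convert the diazoketone 1-[3-(benzyloxy)-6-bromo-2,4-dimethoxyphenyl]-2-diazoethan-1-one A3 into a carbene, methanol A4 would add to give an oxonium ylide, and a chiral phosphoric acid would steer the aldol capture of that ylide by 2,3-bis(benzyloxy)-4-methoxybenzaldehyde A5. The product would be (2R,3R)-1-[3-(benzyloxy)-6-bromo-2,4-dimethoxyphenyl]-3-[2,3-bis(benzyloxy)-4-methoxyphenyl]-3-hydroxy-2-methoxypropan-1-one A6. Ring C would be closed afterwards from A6 by a copper-catalysed intramolecular etherification of the aryl bromide. In its favour, the C3 methoxyl enters from A4 in the C–C bond-forming event, so no separate methylation of a sensitive ketol is needed; on that point it is better than the chosen plan. Both stereocentres are set at once and the union of the two halves is highly convergent. Against it, a 1,2-proton shift of the ylide (plain O–H insertion) competes with trapping, and A5 is an electron-rich, ortho-substituted and therefore weak electrophile. The later C–O coupling exposes the β-hydroxy ketone A6 to base and heat, inviting retro-aldol and elimination, and the end game again needs selective 5-O-demethylation beside the C3 methyl ether. In comparison, it carries all oxygens early, which is equal to alternative 1 and structurally safer than the chosen plan. Mechanistically it depends on two delicate selectivities (ylide trapping and anti selectivity), where the chosen plan uses well-separated events. In step economy it is longer because of the preparation of A3 and A5.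

Alternative 3: The cut is O1–C8a. The anti-aldol (2R,3R)-1-[2-(benzyloxy)-3-hydroxy-4-methoxyphenyl]-3-[2,3-bis(benzyloxy)-4-methoxyphenyl]-3-hydroxy-2-methoxypropan-1-one A7 would be oxidised at its free phenol by the trivalent iodine reagent PhI(OAc)2 in hexafluoroisopropanol. The benzylic hydroxyl would attack the carbon para to the phenol, and rearomatisation would give (2R,3R)-5-(benzyloxy)-2-[2,3-bis(benzyloxy)-4-methoxyphenyl]-6-hydroxy-3,7-dimethoxychroman-4-one A8. In its favour, ring closure uses a C–H bond, with no halogen and no metal, and A8 already holds the C3 methyl ether and every oxygen, so only hydrogenolysis remains. This end game is equal in length to the chosen one and avoids oxidising a finished flavanonol; on that point it is better. Against it, A7 requires an enantio- and diastereoselective anti-aldol of an α-methoxy aryl ketone with a hindered aldehyde. The oxidised phenol of A7 is flanked by two alkoxy groups, so ipso attack and quinone monoketal formation compete with para attack. A8 is a para-alkoxyphenol and more easily oxidised than A7, and the trioxygenated ring B and the benzylic carbinol are also vulnerable to the oxidant. In comparison, both plans rely on a late hypervalent iodine oxidation of an electron-rich phenol, so they are equal in kind of risk. The chosen plan delivers oxygen intramolecularly from iodine bound to the phenol, whereas here a tethered nucleophile must win against several open positions. In step economy this plan is longer up to the key step and equal after it.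

Key step: step 10

Assumption: the (S,S) antipode of the diene ligand in step 5 is taken to deliver the aryl group to the C2 face that leads to 11, by analogy with its sense of induction on cyclic enones; should the sense prove opposite, the (R,R) antipode is used and nothing else changes.

## Route

Step 1
Reactants: 1 1-(2,6-dihydroxy-4-methoxyphenyl)ethan-1-one; 2 benzyl bromide
Product: 3 1-[2-(benzyloxy)-6-hydroxy-4-methoxyphenyl]ethan-1-one
Conditions: K2CO3, acetone, reflux (1.05 equiv of 2)
Reagents that add atoms: benzyl bromide (compound 2), BrCc1ccccc1
Why: Williamson ether synthesis on one of two equivalent phenols; after the first alkylation the remaining hydroxyl is locked in a hydrogen bond to the acetyl carbonyl and is far less nucleophilic, so monoalkylation should dominate.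

Step 2
Reactants: 3 1-[2-(benzyloxy)-6-hydroxy-4-methoxyphenyl]ethan-1-one
Product: 5 5-(benzyloxy)-7-methoxy-4H-chromen-4-one, via enaminone 4 (not isolated)
Conditions: Me2NCH(OMe)2, toluene, 100 °C; then conc. HCl, CH2Cl2, rt
Reagents that add atoms: N,N-dimethylformamide dimethyl acetal, COC(OC)N(C)C
Why: Condensation of the methyl ketone with the amide acetal gives the β-(dimethylamino)enone 4; acid then promotes conjugate addition of the phenol and loss of dimethylamine (6-endo addition–elimination), a standard chromone synthesis.

Step 3
Reactants: 6 2-bromo-5-methoxyphenol; 2 benzyl bromide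
Product: 7 2-(benzyloxy)-1-bromo-4-methoxybenzene
Conditions: K2CO3, DMF, rt
Reagents that add atoms: benzyl bromide (compound 2), BrCc1ccccc1
Why: Williamson ether synthesis of a simple phenol; the aryl bromide is inert under these conditions.

Step 4
Reactants: 7 2-(benzyloxy)-1-bromo-4-methoxybenzene
Product: 10 [2-(benzyloxy)-4-methoxyphenyl]boronic acid, via aryllithium 8 (not isolated), via lithium triisopropyl arylborate 9 (not isolated)
Conditions: n-BuLi, THF, −78 °C; B(OiPr)3, −78 °C → rt; 1 M HCl
Reagents that add atoms: triisopropyl borate, CC(C)OB(OC(C)C)OC(C)C; water, O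
Why: Bromine–lithium exchange is faster than any deprotonation at −78 °C, the aryllithium 8 is trapped by the borate as the ate complex 9, and aqueous acid hydrolyses the B–O bonds to the boronic acid.

Step 5
Reactants: 5 5-(benzyloxy)-7-methoxy-4H-chromen-4-one; 10 [2-(benzyloxy)-4-methoxyphenyl]boronic acid
Product: 11 (2S)-5-(benzyloxy)-2-[2-(benzyloxy)-4-methoxyphenyl]-7-methoxy-2,3-dihydro-4H-chromen-4-one
Conditions: [RhCl(C2H4)2]2 (2.5 mol%), (1S,4S)-2,5-diphenylbicyclo[2.2.2]octa-2,5-diene (5.5 mol%), aq. K3PO4 (0.5 equiv), toluene, 40 °C (2 equiv of 10)
Reagents that add atoms: none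
Why: Rhodium-catalysed asymmetric 1,4-addition of an arylboronic acid to a chromone (Hayashi–Miyaura reaction): transmetalation gives an aryl complex of monovalent rhodium, the C2=C3 bond inserts on the enantioface selected by the chiral diene, and protonolysis of the rhodium enolate releases the flavanone. The new stereocentre C2 is set by the ligand; the (2S) descriptor here is the spatial arrangement called (2R) in the target, and the weakly basic two-phase medium should keep the product from ring opening.

Step 6
Reactants: 11 (2S)-5-(benzyloxy)-2-[2-(benzyloxy)-4-methoxyphenyl]-7-methoxy-2,3-dihydro-4H-chromen-4-one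
Product: 12 {[(2S)-5-(benzyloxy)-2-[2-(benzyloxy)-4-methoxyphenyl]-7-methoxy-2H-chromen-4-yl]oxy}(trimethyl)silane
Conditions: TMSOTf, Et3N, CH2Cl2, 0 °C; non-aqueous work-up, used crude
Reagents that add atoms: trimethylsilyl trifluoromethanesulfonate, C[Si](C)(C)OS(=O)(=O)C(F)(F)F
Why: Soft enolisation with a silyl triflate and a tertiary amine gives the silyl enol ether without a free enolate, so β-elimination of the ring A phenoxide and loss of the C2 configuration are avoided.

Step 7
Reactants: 12 {[(2S)-5-(benzyloxy)-2-[2-(benzyloxy)-4-methoxyphenyl]-7-methoxy-2H-chromen-4-yl]oxy}(trimethyl)silane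
Product: 14 (2R,3R)-5-(benzyloxy)-2-[2-(benzyloxy)-4-methoxyphenyl]-3-hydroxy-7-methoxy-2,3-dihydro-4H-chromen-4-one, via silyloxy epoxide 13 (not isolated)
Conditions: DMDO, acetone/CH2Cl2, −40 → 0 °C; then aq. citric acid, THF, 0 °C
Reagents that add atoms: dimethyldioxirane, CC1(C)OO1
Why: Rubottom oxidation: the dioxirane epoxidises the electron-rich C3=C4 bond on the face opposite the C2 aryl group, and mild acid opens the silyloxy epoxide 13 with loss of the silyl group to the α-hydroxy ketone. C3 is thereby set trans to the aryl group by substrate control from C2, which is also the thermodynamically preferred diequatorial arrangement.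

Step 8
Reactants: 14 (2R,3R)-5-(benzyloxy)-2-[2-(benzyloxy)-4-methoxyphenyl]-3-hydroxy-7-methoxy-2,3-dihydro-4H-chromen-4-one
Product: 15 (2R,3R)-5-(benzyloxy)-2-[2-(benzyloxy)-4-methoxyphenyl]-3,7-dimethoxy-2,3-dihydro-4H-chromen-4-one
Conditions: Me3OBF4, 1,8-bis(dimethylamino)naphthalene, 4 Å MS, CH2Cl2, 0 °C → rt
Reagents that add atoms: trimethyloxonium tetrafluoroborate, C[O+](C)C.F[B-](F)(F)F
Why: O-Methylation of a secondary alcohol by an oxonium salt with a hindered, non-nucleophilic proton scavenger; the base is too hindered to enolise the ketone quickly, so ring opening and C3 epimerisation should be avoided and both stereocentres are carried through unchanged.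

Step 9
Reactants: 15 (2R,3R)-5-(benzyloxy)-2-[2-(benzyloxy)-4-methoxyphenyl]-3,7-dimethoxy-2,3-dihydro-4H-chromen-4-one
Product: 16 (2R,3R)-5-hydroxy-2-(2-hydroxy-4-methoxyphenyl)-3,7-dimethoxy-2,3-dihydro-4H-chromen-4-one
Conditions: H2 (1 atm), 10% Pd/C, EtOAc, rt
Reagents that add atoms: none
Why: Catalytic hydrogenolysis of two aryl benzyl ethers under neutral conditions; these should cleave much faster than the cyclic benzylic C2–O1 bond is broken or the electron-rich aryl ketone is reduced, and the three methyl ethers and both stereocentres are untouched.

Step 10
Reactants: 16 (2R,3R)-5-hydroxy-2-(2-hydroxy-4-methoxyphenyl)-3,7-dimethoxy-2,3-dihydro-4H-chromen-4-one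
Product: 18 (2R,3R)-2-(2,3-dihydroxy-4-methoxyphenyl)-5,6-dihydroxy-3,7-dimethoxychroman-4-one, via bis-quinone 17 (not isolated)
Conditions: IBX (2.4 equiv), DMF, 0 °C → rt, Ar; then Na2S2O4, H2O, 0 °C
Reagents that add atoms: 2-iodoxybenzoic acid, O=C1OI(=O)(O)c2ccccc12
Why: Each free phenol exchanges with the hydroxyl ligand on the pentavalent iodine of IBX to give an aryloxy-iodane; the iodyl oxygen is then passed intramolecularly to the neighbouring ring carbon (iodine becoming trivalent), and the resulting catechol–iodane collapses to the ortho-quinone with release of 2-iodobenzoic acid (monovalent iodine), so one equivalent of oxidant serves each ring. The closest known reaction type is the regioselective IBX oxidation of electron-rich phenols to ortho-quinones followed by in situ reduction to catechols, which has been used on flavonoid ring B phenols; its extension to the hydrogen-bonded 5-hydroxyl of ring A is the less secure half. No ring is closed and no stereocentre is created; the two new bonds are C6–O and C3'–O. The step needs site selectivity, and the substrate secures it: oxygen is delivered only ortho to the iodine-bound oxygen and each phenol has a single unsubstituted ortho carbon (C6 between the 5-hydroxyl and the 7-methoxyl, C3' between the 2'-hydroxyl and the 4'-methoxyl), so C8 and C5' are out of reach. C6 should remain nucleophilic despite the chelated carbonyl because the 7-methoxyl and O1 are ortho and para to it, and DMF as a hydrogen-bond acceptor should loosen the chelate enough for ligand exchange. Chemoselectivity against dehydrogenation across C2–C3 rests on temperature, since that mode of IBX reactivity needs heating. The configurational risk is tautomerisation of the ring B quinone through the C2–H bond, so aqueous Na2S2O4 is added as soon as the phenols are consumed and reduces bis-quinone 17 to the two catechols of 18 under argon.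

## Compound list

1 | 1-(2,6-dihydroxy-4-methoxyphenyl)ethan-1-one (2',6'-dihydroxy-4'-methoxyacetophenone) | CC(=O)c1c(O)cc(OC)cc1O | starting material
2 | benzyl bromide | BrCc1ccccc1 | starting material
3 | 1-[2-(benzyloxy)-6-hydroxy-4-methoxyphenyl]ethan-1-one | CC(=O)c1c(O)cc(OC)cc1OCc1ccccc1 | intermediate
4 | (E)-1-[2-(benzyloxy)-6-hydroxy-4-methoxyphenyl]-3-(dimethylamino)prop-2-en-1-one | CN(C)/C=C/C(=O)c1c(O)cc(OC)cc1OCc1ccccc1 | intermediate (not isolated)
5 | 5-(benzyloxy)-7-methoxy-4H-chromen-4-one | O=c1ccoc2cc(OC)cc(OCc3ccccc3)c12 | intermediate
6 | 2-bromo-5-methoxyphenol | COc1ccc(Br)c(O)c1 | starting material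
7 | 2-(benzyloxy)-1-bromo-4-methoxybenzene | COc1ccc(Br)c(OCc2ccccc2)c1 | intermediate
8 | [2-(benzyloxy)-4-methoxyphenyl]lithium | [Li]c1ccc(OC)cc1OCc1ccccc1 | intermediate (not isolated)
9 | lithium [2-(benzyloxy)-4-methoxyphenyl]tri(propan-2-yloxy)borate | [Li+].COc1ccc([B-](OC(C)C)(OC(C)C)OC(C)C)c(OCc2ccccc2)c1 | intermediate (not isolated)
10 | [2-(benzyloxy)-4-methoxyphenyl]boronic acid | COc1ccc(B(O)O)c(OCc2ccccc2)c1 | intermediate
11 | (2S)-5-(benzyloxy)-2-[2-(benzyloxy)-4-methoxyphenyl]-7-methoxy-2,3-dihydro-4H-chromen-4-one | COc1ccc([C@H]2Oc3cc(OC)cc(OCc4ccccc4)c3C(=O)C2)c(OCc2ccccc2)c1 | intermediate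
12 | {[(2S)-5-(benzyloxy)-2-[2-(benzyloxy)-4-methoxyphenyl]-7-methoxy-2H-chromen-4-yl]oxy}(trimethyl)silane | COc1ccc([C@H]2Oc3cc(OC)cc(OCc4ccccc4)c3C(O[Si](C)(C)C)=C2)c(OCc2ccccc2)c1 | intermediate
13 | (2R,3R,4R)-5-(benzyloxy)-2-[2-(benzyloxy)-4-methoxyphenyl]-3,4-epoxy-7-methoxy-4-[(trimethylsilyl)oxy]chromane (epoxide oxygen on the face opposite the C2 aryl group) | COc1ccc([C@H]2Oc3cc(OC)cc(OCc4ccccc4)c3[C@]4(O[Si](C)(C)C)O[C@H]24)c(OCc2ccccc2)c1 | intermediate (not isolated)
14 | (2R,3R)-5-(benzyloxy)-2-[2-(benzyloxy)-4-methoxyphenyl]-3-hydroxy-7-methoxy-2,3-dihydro-4H-chromen-4-one | COc1ccc([C@H]2Oc3cc(OC)cc(OCc4ccccc4)c3C(=O)[C@@H]2O)c(OCc2ccccc2)c1 | intermediate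
15 | (2R,3R)-5-(benzyloxy)-2-[2-(benzyloxy)-4-methoxyphenyl]-3,7-dimethoxy-2,3-dihydro-4H-chromen-4-one | COc1ccc([C@H]2Oc3cc(OC)cc(OCc4ccccc4)c3C(=O)[C@@H]2OC)c(OCc2ccccc2)c1 | intermediate
16 | (2R,3R)-5-hydroxy-2-(2-hydroxy-4-methoxyphenyl)-3,7-dimethoxy-2,3-dihydro-4H-chromen-4-one | COc1ccc([C@H]2Oc3cc(OC)cc(O)c3C(=O)[C@@H]2OC)c(O)c1 | intermediate
17 | (2R,3R)-3,7-dimethoxy-2-(4-methoxy-5,6-dioxocyclohexa-1,3-dien-1-yl)-2,3-dihydro-4H-chromene-4,5,6-trione | COC1=CC=C([C@H]2OC3=C(C(=O)[C@@H]2OC)C(=O)C(=O)C(OC)=C3)C(=O)C1=O | intermediate (not isolated)
18 | (2R,3R)-2-(2,3-dihydroxy-4-methoxyphenyl)-5,6-dihydroxy-3,7-dimethoxychroman-4-one | COc1ccc([C@H]2Oc3cc(OC)c(O)c(O)c3C(=O)[C@@H]2OC)c(O)c1O | target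

## Step count and least certain steps

Total steps: 10. Longest linear sequence: 8 steps (steps 1, 2, 5, 6, 7, 8, 9, 10, or equally 3, 4, 5, 6, 7, 8, 9, 10).

**Step 10 (key step).** The most likely failure is incomplete ligand exchange of the chelated C5 hydroxyl at iodine, so that ring B is oxidised while ring A lags. During that delay the ring B quinone can tautomerise through C2–H (epimerisation or ring opening) or be attacked by nucleophiles, and warming to force ring A invites dehydrogenation across C2–C3. The fallback forms the same two C–O bonds by C-formylation and aryl-to-oxygen migration instead of direct oxygen transfer; it sets out from 16 and returns at 18. Magnesium-mediated ortho-formylation (MgCl2, Et3N, paraformaldehyde, THF, reflux) delivers a formyl group only ortho to each phenoxide oxygen, at C6 and C3', and should give (2R,3R)-2-(3-formyl-2-hydroxy-4-methoxyphenyl)-5-hydroxy-3,7-dimethoxy-4-oxo-3,4-dihydro-2H-chromene-6-carbaldehyde F1. The amine is a weak base and the C4 carbonyl is held in a magnesium chelate with the C5 phenoxide, but base-induced ring opening remains the point to watch in this operation. Dakin-type oxidation with mCPBA in CH2Cl2 at 0 °C should then give the bis-formate (2R,3R)-2-[3-(formyloxy)-2-hydroxy-4-methoxyphenyl]-5-hydroxy-3,7-dimethoxy-4-oxo-3,4-dihydro-2H-chromen-6-yl formate F2, and dilute aqueous HCl in THF should cleave F2 to 18.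

**Step 5.** The ortho-benzyloxy group can slow transmetalation and insertion so that protodeboronation of 10 takes over. The electron-rich vinylogous ester 5 is a sluggish acceptor, and any base-induced ring opening of 11 erodes its enantiomeric purity. The fallback replaces asymmetric catalysis by a classical chalcone route with resolution; it sets out from 3 and returns at 11. Claisen–Schmidt condensation of 3 with commercial 2-(benzyloxy)-4-methoxybenzaldehyde F3 (KOH, EtOH, rt) should give the chalcone (E)-1-[2-(benzyloxy)-6-hydroxy-4-methoxyphenyl]-3-[2-(benzyloxy)-4-methoxyphenyl]prop-2-en-1-one F4. Oxa-Michael cyclisation (NaOAc, EtOH, reflux) should give the racemic flavanone rac-5-(benzyloxy)-2-[2-(benzyloxy)-4-methoxyphenyl]-7-methoxy-2,3-dihydro-4H-chromen-4-one F5. Preparative chromatography on a chiral stationary phase then separates 11 from its enantiomer (2R)-5-(benzyloxy)-2-[2-(benzyloxy)-4-methoxyphenyl]-7-methoxy-2,3-dihydro-4H-chromen-4-one F6, and F6 can be returned to F5 by the same NaOAc treatment through ring opening and reclosure.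

**Step 8.** The likely failure is slow alkylation of the hindered, hydrogen-bonded hydroxyl, giving long exposure during which base-triggered β-elimination of the ring A phenoxide or epimerisation at C3 can occur. The fallback changes the alkylation from a base-assisted oxonium transfer to an acid-catalysed diazoalkane alkylation: TMSCHN2 with catalytic aqueous HBF4 in CH2Cl2 at 0 °C, setting out from 14 and returning directly at 15, with no base present at any point. This fallback makes no compound outside the list and is entered as F0.

**Step 9.** The likely failure is over-reduction: hydrogenolytic opening of the benzylic C2–O1 bond, which the ortho and para oxygens of ring B activate, or slow cleavage of the hindered peri benzyl ether leading to prolonged exposure. The fallback replaces surface hydrogenolysis by Lewis-acid debenzylation with a cation scavenger: BCl3 and pentamethylbenzene in CH2Cl2 at −78 °C, setting out from 15 and returning at 16. At that temperature the methyl ethers should survive. This fallback makes no compound outside the list and is entered as F0.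

## Further compounds

F1 | step 10 | (2R,3R)-2-(3-formyl-2-hydroxy-4-methoxyphenyl)-5-hydroxy-3,7-dimethoxy-4-oxo-3,4-dihydro-2H-chromene-6-carbaldehyde | COc1ccc([C@H]2Oc3cc(OC)c(C=O)c(O)c3C(=O)[C@@H]2OC)c(O)c1C=O
F2 | step 10 | (2R,3R)-2-[3-(formyloxy)-2-hydroxy-4-methoxyphenyl]-5-hydroxy-3,7-dimethoxy-4-oxo-3,4-dihydro-2H-chromen-6-yl formate | COc1ccc([C@H]2Oc3cc(OC)c(OC=O)c(O)c3C(=O)[C@@H]2OC)c(O)c1OC=O
F3 | step 5 | 2-(benzyloxy)-4-methoxybenzaldehyde | COc1ccc(C=O)c(OCc2ccccc2)c1
F4 | step 5 | (E)-1-[2-(benzyloxy)-6-hydroxy-4-methoxyphenyl]-3-[2-(benzyloxy)-4-methoxyphenyl]prop-2-en-1-one | COc1ccc(/C=C/C(=O)c2c(O)cc(OC)cc2OCc2ccccc2)c(OCc2ccccc2)c1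
F5 | step 5 | rac-5-(benzyloxy)-2-[2-(benzyloxy)-4-methoxyphenyl]-7-methoxy-2,3-dihydro-4H-chromen-4-one | COc1ccc(C2Oc3cc(OC)cc(OCc4ccccc4)c3C(=O)C2)c(OCc2ccccc2)c1
F6 | step 5 | (2R)-5-(benzyloxy)-2-[2-(benzyloxy)-4-methoxyphenyl]-7-methoxy-2,3-dihydro-4H-chromen-4-one | COc1ccc([C@@H]2Oc3cc(OC)cc(OCc4ccccc4)c3C(=O)C2)c(OCc2ccccc2)c1
F0 | step 8 | none | none
F0 | step 9 | none | none
A1 | alternative 1 | 2-[4-(benzyloxy)-2-formyl-3,5-dimethoxyphenoxy]-2-[2,3-bis(benzyloxy)-4-methoxyphenyl]acetaldehyde (racemic) | COc1ccc(C(C=O)Oc2cc(OC)c(OCc3ccccc3)c(OC)c2C=O)c(OCc2ccccc2)c1OCc1ccccc1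
A2 | alternative 1 | (2R,3R)-6-(benzyloxy)-2-[2,3-bis(benzyloxy)-4-methoxyphenyl]-3-hydroxy-5,7-dimethoxychroman-4-one | COc1ccc([C@H]2Oc3cc(OC)c(OCc4ccccc4)c(OC)c3C(=O)[C@@H]2O)c(OCc2ccccc2)c1OCc1ccccc1
A3 | alternative 2 | 1-[3-(benzyloxy)-6-bromo-2,4-dimethoxyphenyl]-2-diazoethan-1-one | COc1cc(Br)c(C(=O)C=[N+]=[N-])c(OC)c1OCc1ccccc1
A4 | alternative 2 | methanol | CO
A5 | alternative 2 | 2,3-bis(benzyloxy)-4-methoxybenzaldehyde | COc1ccc(C=O)c(OCc2ccccc2)c1OCc1ccccc1
A6 | alternative 2 | (2R,3R)-1-[3-(benzyloxy)-6-bromo-2,4-dimethoxyphenyl]-3-[2,3-bis(benzyloxy)-4-methoxyphenyl]-3-hydroxy-2-methoxypropan-1-one | COc1ccc([C@@H](O)[C@@H](OC)C(=O)c2c(Br)cc(OC)c(OCc3ccccc3)c2OC)c(OCc2ccccc2)c1OCc1ccccc1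
A7 | alternative 3 | (2R,3R)-1-[2-(benzyloxy)-3-hydroxy-4-methoxyphenyl]-3-[2,3-bis(benzyloxy)-4-methoxyphenyl]-3-hydroxy-2-methoxypropan-1-one | COc1ccc([C@@H](O)[C@@H](OC)C(=O)c2ccc(OC)c(O)c2OCc2ccccc2)c(OCc2ccccc2)c1OCc1ccccc1
A8 | alternative 3 | (2R,3R)-5-(benzyloxy)-2-[2,3-bis(benzyloxy)-4-methoxyphenyl]-6-hydroxy-3,7-dimethoxychroman-4-one | COc1ccc([C@H]2Oc3cc(OC)c(O)c(OCc4ccccc4)c3C(=O)[C@@H]2OC)c(OCc2ccccc2)c1OCc1ccccc1
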